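**Retrosynthetic overview**

1. Target ⇐ its octamethyl ether (BBr3) ⇐ acid-induced Friedel–Crafts closure of the seven-membered ring, joining the ortho carbon of a 3,5-dimethoxyphenyl group to the benzylic carbon of a 2,4-dimethoxystilbene. The stilbene precursor has a C2 axis through the central benzene, so either 3,5-dimethoxyphenyl group gives the same product.
2. Stilbene ⇐ aromatic ester on the central ring (reduction, oxidation, Horner–Wadsworth–Emmons). Both 3-aryl groups ⇐ the two C3 carboxyl groups by one double decarboxylative arylation.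
3. Feature on which the plan rests: in each dihydrofuran, C3 is bonded to the central-benzene carbon ortho to the ring oxygen and carries one more carbon. This O1–C2(aryl)–C3(C)–C3a pattern is what is left when the fused arene of a 2-arylchroman-4-one shifts from C4 to C3 and C4 leaves the ring as an ester, so each dihydrofuran ⇐ flavanone by oxidative ring contraction.
4. Each flavanone ⇐ chromone + 4-methoxyphenylboronic acid (enantioselective conjugate addition) ⇐ ortho-hydroxyacetophenone. The first comes from methyl 3,5-dihydroxybenzoate, the second is grown next to the benzyl-protected oxygen of the first ring-contraction product.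
5. Order of ring formation: pyranone 1, dihydrofuran A (contraction), pyranone 2, dihydrofuran B (contraction), seven-membered ring.

Key step: step 5

Assumption: the S enantiomer of the pyridine–oxazoline ligand is taken to deliver the aryl group to the chromone face that gives the 2R flavanone, by analogy with its sense towards cyclic enones; if the sense proves opposite, the R ligand is used.

**Route**

Step 1
Reactants: 1 methyl 3,5-dihydroxybenzoate
Product: 2 methyl 2-acetyl-3,5-dihydroxybenzoate
Conditions: AcOH (1.5 equiv), BF3·OEt2 (as solvent), 90 °C; aq. NaOAc work-up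
Reagents that add atoms: acetic acid CC(=O)O
Why: BF3-promoted Friedel–Crafts C-acetylation (Nencki type) of a 5-substituted resorcinol should go to the position para to one hydroxyl and ortho to the other, here C2 next to the ester (C2 and C6 are equivalent), and the first acyl group deactivates the ring against a second one.

Step 2
Reactants: 2 methyl 2-acetyl-3,5-dihydroxybenzoate
Product: 3 methyl 2-acetyl-5-(benzyloxy)-3-hydroxybenzoate
Conditions: BnBr (1.05 equiv), K2CO3, acetone, reflux
Reagents that add atoms: benzyl bromide BrCc1ccccc1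
Why: Williamson ether synthesis in which the 3-hydroxyl is held in a hydrogen bond to the acetyl carbonyl, so the more acidic free 5-hydroxyl should be benzylated selectively under a weak base that does not enolise the ketone towards the neighbouring ester.

Step 3
Reactants: 3 methyl 2-acetyl-5-(benzyloxy)-3-hydroxybenzoate
Product: 5 methyl 7-(benzyloxy)-4-oxo-4H-chromene-5-carboxylate, via enaminone 4 (not isolated)
Conditions: Me2NCH(OMe)2, toluene, 90 °C; then conc. HCl, CH2Cl2, rt
Reagents that add atoms: N,N-dimethylformamide dimethyl acetal COC(OC)N(C)C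
Why: Enaminone formation followed by acid-induced addition of the phenol and loss of dimethylamine is the standard chromone synthesis from 2-hydroxyacetophenones, and it keeps strong base away from the ketone–ester pair, which a Claisen–Schmidt route would expose to Dieckmann-type closure and saponification.

Step 4
Reactants: 5 methyl 7-(benzyloxy)-4-oxo-4H-chromene-5-carboxylate; 6 4-methoxyphenylboronic acid
Product: 7 methyl (2R)-7-(benzyloxy)-2-(4-methoxyphenyl)-4-oxochromane-5-carboxylate
Conditions: Pd(OCOCF3)2 (5 mol %), (S)-4-tert-butyl-2-(pyridin-2-yl)-4,5-dihydrooxazole (6 mol %), NH4PF6 (30 mol %), H2O (5 equiv), ClCH2CH2Cl, 60 °C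
Reagents that add atoms: none
Why: Enantioselective conjugate (1,4-) addition of an arylboronic acid to a chromone under cationic divalent palladium, in which the pyridine–oxazoline ligand blocks one face of the pyranone so that C2 should be formed R, while the neutral medium avoids retro-oxa-Michael racemisation.

Step 5
Reactants: 7 methyl (2R)-7-(benzyloxy)-2-(4-methoxyphenyl)-4-oxochromane-5-carboxylate
Product: 9 dimethyl (2R,3R)-6-(benzyloxy)-2-(4-methoxyphenyl)-2,3-dihydro-1-benzofuran-3,4-dicarboxylate (trans), via methyl enol ether 8 (not isolated)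
Conditions: PhI(OAc)2 (1.2 equiv), conc. H2SO4 (1 equiv), HC(OMe)3, 0 °C → rt; then NaOMe (0.2 equiv), MeOH, rt
Reagents that add atoms: trimethyl orthoformate COC(OC)OC
Why: Sulfuric acid and the orthoformate should turn the C4 ketone into enol ether 8, whose C3 adds to the trivalent iodine of PhI(OAc)2 while methanol returns to C4. With the 2-aryl group equatorial, the C3–I bond lies antiperiplanar to the C4–C4a bond, so the central arene shifts from C4 to C3 through a bridged phenonium ion as iodobenzene leaves, and the dimethoxycarbenium ion left at the old C4 collapses to the methyl ester. The closest known reaction type is the oxidative rearrangement of aryl ketones and flavanones by PhI(OAc)2 or Tl(NO3)3 in trimethyl orthoformate, which gives methyl 2-aryl-2,3-dihydrobenzofuran-3-carboxylates. The dihydrofuran is not closed end to end; it arises by contraction of the pyranone through this 1,2-shift, and the only new skeletal bond is arene–C3. C2 keeps its configuration because the medium is acidic, and C3 is set trans to the 2-aryl group by the anti shift and, being α to the ester, by the closing methoxide equilibration under control of C2. The selectivity needed is migration of the fused arene rather than of the 2-aryl group (isoflavone) or dehydrogenation (flavone); it is secured by the antiperiplanar ring bond, by the oxygen on C4 that pushes the shift, and by the O1 and 7-benzyloxy donors ortho and para to the migrating carbon.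

Step 6
Reactants: 9 dimethyl (2R,3R)-6-(benzyloxy)-2-(4-methoxyphenyl)-2,3-dihydro-1-benzofuran-3,4-dicarboxylate
Product: 10 dimethyl (2R,3R)-5-acetyl-6-(benzyloxy)-2-(4-methoxyphenyl)-2,3-dihydro-1-benzofuran-3,4-dicarboxylate
Conditions: AcCl (1.5 equiv), SnCl4 (2 equiv), CH2Cl2, −20 → 0 °C
Reagents that add atoms: acetyl chloride CC(Cl)=O
Why: Friedel–Crafts acylation at C5, which is para to the ring oxygen and ortho to the benzyloxy group and should be the most nucleophilic site, following the habit of 3,5-dialkoxybenzoates to react ortho to the ester and not between the two oxygens; the anisyl ring is far less activated.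

Step 7
Reactants: 10 dimethyl (2R,3R)-5-acetyl-6-(benzyloxy)-2-(4-methoxyphenyl)-2,3-dihydro-1-benzofuran-3,4-dicarboxylate
Product: 11 dimethyl (2R,3R)-5-acetyl-6-hydroxy-2-(4-methoxyphenyl)-2,3-dihydro-1-benzofuran-3,4-dicarboxylate
Conditions: H2 (1 atm), 10% Pd/C, EtOAc, rt, stopped after one equivalent of H2
Reagents that add atoms: none
Why: Hydrogenolysis of the aryl benzyl ether, which should be much faster than reduction of the twisted, doubly ortho-substituted ketone or cleavage of the cyclic benzylic C2–O bond.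

Step 8
Reactants: 11 dimethyl (2R,3R)-5-acetyl-6-hydroxy-2-(4-methoxyphenyl)-2,3-dihydro-1-benzofuran-3,4-dicarboxylate
Product: 13 dimethyl (2R,3R)-2-(4-methoxyphenyl)-5-oxo-2,3-dihydro-5H-furo[3,2-g]chromene-3,4-dicarboxylate, via enaminone 12 (not isolated)
Conditions: Me2NCH(OMe)2, toluene, 90 °C; then conc. HCl, CH2Cl2, rt
Reagents that add atoms: N,N-dimethylformamide dimethyl acetal COC(OC)N(C)C
Why: The same enaminone/acid chromone synthesis as in step 3; C3 of the dihydrofuran carries a single hydrogen and cannot condense with the acetal, and no stereocentre is touched.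

Step 9
Reactants: 13 dimethyl (2R,3R)-2-(4-methoxyphenyl)-5-oxo-2,3-dihydro-5H-furo[3,2-g]chromene-3,4-dicarboxylate; 6 4-methoxyphenylboronic acid
Product: 14 dimethyl (2R,3R,7R)-2,7-bis(4-methoxyphenyl)-5-oxo-2,3,6,7-tetrahydro-5H-furo[3,2-g]chromene-3,4-dicarboxylate
Conditions: Pd(OCOCF3)2 (5 mol %), (S)-4-tert-butyl-2-(pyridin-2-yl)-4,5-dihydrooxazole (6 mol %), NH4PF6 (30 mol %), H2O (5 equiv), ClCH2CH2Cl, 60 °C
Reagents that add atoms: none
Why: The same palladium-catalysed enantioselective conjugate arylation as in step 4, in which the ligand and not the remote dihydrofuran stereocentres should set C7 as R, giving the second aryl-bearing carbon the same absolute sense as the first.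

Step 10
Reactants: 14 dimethyl (2R,3R,7R)-2,7-bis(4-methoxyphenyl)-5-oxo-2,3,6,7-tetrahydro-5H-furo[3,2-g]chromene-3,4-dicarboxylate
Product: 16 trimethyl (2R,3R,5R,6R)-2,6-bis(4-methoxyphenyl)-2,3,5,6-tetrahydrobenzo[1,2-b:5,4-b']difuran-3,4,5-tricarboxylate (both rings trans, C2-symmetric), via methyl enol ether 15 (not isolated)
Conditions: PhI(OAc)2 (1.2 equiv), conc. H2SO4 (1 equiv), HC(OMe)3, 0 °C → rt; then NaOMe (0.2 equiv), MeOH, rt
Reagents that add atoms: trimethyl orthoformate COC(OC)OC
Why: Second oxidative ring contraction by 1,2-aryl shift (the reaction of step 5), in which enol ether 15 is iodinated at C6, the central arene moves from C5 to C6, and the new ester-bearing stereocentre is equilibrated trans to its 2-aryl neighbour under control of that neighbour.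

Step 11
Reactants: 16 trimethyl (2R,3R,5R,6R)-2,6-bis(4-methoxyphenyl)-2,3,5,6-tetrahydrobenzo[1,2-b:5,4-b']difuran-3,4,5-tricarboxylate
Product: 17 (2R,3R,5R,6R)-4-(methoxycarbonyl)-2,6-bis(4-methoxyphenyl)-2,3,5,6-tetrahydrobenzo[1,2-b:5,4-b']difuran-3,5-dicarboxylic acid
Conditions: LiOH·H2O (3 equiv), THF/H2O, 0 °C → rt; then 1 M HCl
Reagents that add atoms: lithium hydroxide [Li+].[OH-]
Why: Saponification in which the two aliphatic esters should be hydrolysed while the aromatic ester, flanked by two substituted ortho carbons like a mesitoate, resists hydroxide; E1cB ring opening is the reverse of a 5-endo-trig closure and is disfavoured, and any epimerisation returns the trans acids.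

Step 12
Reactants: 17 (2R,3R,5R,6R)-4-(methoxycarbonyl)-2,6-bis(4-methoxyphenyl)-2,3,5,6-tetrahydrobenzo[1,2-b:5,4-b']difuran-3,5-dicarboxylic acid
Product: 18 3,5-bis(1,3-dioxoisoindolin-2-yl) 4-methyl (2R,3R,5R,6R)-2,6-bis(4-methoxyphenyl)-2,3,5,6-tetrahydrobenzo[1,2-b:5,4-b']difuran-3,4,5-tricarboxylate
Conditions: N-hydroxyphthalimide (2.4 equiv), iPrN=C=NiPr (2.4 equiv), DMAP (cat.), CH2Cl2, rt
Reagents that add atoms: N-hydroxyphthalimide O=C1c2ccccc2C(=O)N1O
Why: Carbodiimide (Steglich-type) esterification of both acids with N-hydroxyphthalimide should give the redox-active esters without touching a stereocentre.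

Step 13
Reactants: 18 3,5-bis(1,3-dioxoisoindolin-2-yl) 4-methyl (2R,3R,5R,6R)-2,6-bis(4-methoxyphenyl)-2,3,5,6-tetrahydrobenzo[1,2-b:5,4-b']difuran-3,4,5-tricarboxylate; 19 1-bromo-3,5-dimethoxybenzene
Product: 22 methyl (2R,3R,5R,6R)-3,5-bis(3,5-dimethoxyphenyl)-2,6-bis(4-methoxyphenyl)-2,3,5,6-tetrahydrobenzo[1,2-b:5,4-b']difuran-4-carboxylate, via arylmagnesium bromide 20 (not isolated), via arylzinc chloride 21 (not isolated)
Conditions: 19, Mg, LiCl, THF, rt; ZnCl2, THF; then 18, NiCl2·glyme (20 mol %), 4,4'-di-tert-butyl-2,2'-bipyridine (40 mol %), THF/DMF, rt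
Reagents that add atoms: none
Why: Nickel-catalysed decarboxylative Negishi arylation of redox-active esters, in which single-electron reduction expels CO2 and phthalimide anion and the benzylic C3 and C5 radicals are captured by aryl–nickel on the face anti to the neighbouring 4-methoxyphenyl group, so both new stereocentres should be set trans under control of C2 and C6.

Step 14
Reactants: 22 methyl (2R,3R,5R,6R)-3,5-bis(3,5-dimethoxyphenyl)-2,6-bis(4-methoxyphenyl)-2,3,5,6-tetrahydrobenzo[1,2-b:5,4-b']difuran-4-carboxylate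
Product: 23 [(2R,3R,5R,6R)-3,5-bis(3,5-dimethoxyphenyl)-2,6-bis(4-methoxyphenyl)-2,3,5,6-tetrahydrobenzo[1,2-b:5,4-b']difuran-4-yl]methanol
Conditions: LiAlH4, THF, 0 °C → reflux
Reagents that add atoms: none
Why: Hydride reduction of the hindered aromatic ester with LiAlH4 should give the benzylic alcohol, the dihydrofurans and aryl ethers being inert to hydride.

Step 15
Reactants: 23 [(2R,3R,5R,6R)-3,5-bis(3,5-dimethoxyphenyl)-2,6-bis(4-methoxyphenyl)-2,3,5,6-tetrahydrobenzo[1,2-b:5,4-b']difuran-4-yl]methanol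
Product: 24 (2R,3R,5R,6R)-3,5-bis(3,5-dimethoxyphenyl)-2,6-bis(4-methoxyphenyl)-2,3,5,6-tetrahydrobenzo[1,2-b:5,4-b']difuran-4-carbaldehyde
Conditions: Dess–Martin periodinane (1.3 equiv), CH2Cl2, rt
Reagents that add atoms: none
Why: Dess–Martin oxidation of the benzylic alcohol should stop at the aldehyde under near-neutral conditions that leave the dihydrofurans alone.

Step 16
Reactants: 25 (2,4-dimethoxyphenyl)methanol
Product: 26 diethyl (2,4-dimethoxybenzyl)phosphonate
Conditions: P(OEt)3, ZnI2, toluene, reflux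
Reagents that add atoms: triethyl phosphite CCOP(OCC)OCC
Why: Zinc iodide-mediated Michaelis–Arbuzov-type conversion of an electron-rich benzylic alcohol into its diethyl phosphonate, which avoids the unstable 2,4-dimethoxybenzyl halide.

Step 17
Reactants: 24 (2R,3R,5R,6R)-3,5-bis(3,5-dimethoxyphenyl)-2,6-bis(4-methoxyphenyl)-2,3,5,6-tetrahydrobenzo[1,2-b:5,4-b']difuran-4-carbaldehyde; 26 diethyl (2,4-dimethoxybenzyl)phosphonate
Product: 27 (2R,3R,5R,6R)-4-[(E)-2-(2,4-dimethoxyphenyl)ethenyl]-3,5-bis(3,5-dimethoxyphenyl)-2,6-bis(4-methoxyphenyl)-2,3,5,6-tetrahydrobenzo[1,2-b:5,4-b']difuran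
Conditions: KOtBu, THF, 0 °C → rt
Reagents that add atoms: none
Why: Horner–Wadsworth–Emmons olefination, in which the benzylic phosphonate anion should add even to the di-ortho-substituted aldehyde and give the E stilbene, whose geometry is lost in the next step anyway.

Step 18
Reactants: 27 (2R,3R,5R,6R)-4-[(E)-2-(2,4-dimethoxyphenyl)ethenyl]-3,5-bis(3,5-dimethoxyphenyl)-2,6-bis(4-methoxyphenyl)-2,3,5,6-tetrahydrobenzo[1,2-b:5,4-b']difuran
Product: 28 octa-O-methyl ether of the target (seven-membered ring closed, all five stereocentres R)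
Conditions: MeSO3H (1 equiv), CH2Cl2, −20 → 0 °C
Reagents that add atoms: none
Why: Acid-induced intramolecular Friedel–Crafts alkylation closing the seven-membered ring, in which protonation at the alkene carbon next to the central ring gives the 2,4-dimethoxybenzyl cation and the ortho carbon of either of the two equivalent 3,5-dimethoxyphenyl groups attacks it; the new stereocentre is controlled by the adjacent dihydrofuran (aryl pseudo-equatorial, cis to the neighbouring C3 hydrogen), and since the alkylation is reversible the more stable R epimer should prevail.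

Step 19
Reactants: 28 octa-O-methyl ether of the target
Product: 29 target CNP0154047.1 (all five stereocentres R)
Conditions: BBr3 (20 equiv), CH2Cl2, −78 °C → rt; then H2O/MeOH
Reagents that add atoms: none
Why: Lewis-acid ether cleavage in which BBr3 should remove all eight methyl groups by bromide attack at the O-methyl carbons, the trans-2,3-diaryl-dihydrofurans keeping their configuration because any C2–O ionisation recloses to the trans ring.

**Compound list**

1 | methyl 3,5-dihydroxybenzoate | COC(=O)c1cc(O)cc(O)c1 | starting material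
2 | methyl 2-acetyl-3,5-dihydroxybenzoate | COC(=O)c1cc(O)cc(O)c1C(C)=O | intermediate
3 | methyl 2-acetyl-5-(benzyloxy)-3-hydroxybenzoate | COC(=O)c1cc(OCc2ccccc2)cc(O)c1C(C)=O | intermediate
4 | methyl 5-(benzyloxy)-2-[(E)-3-(dimethylamino)prop-2-enoyl]-3-hydroxybenzoate | COC(=O)c1cc(OCc2ccccc2)cc(O)c1C(=O)/C=C/N(C)C | intermediate (not isolated)
5 | methyl 7-(benzyloxy)-4-oxo-4H-chromene-5-carboxylate | COC(=O)c1cc(OCc2ccccc2)cc2occc(=O)c12 | intermediate
6 | 4-methoxyphenylboronic acid | COc1ccc(B(O)O)cc1 | starting material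
7 | methyl (2R)-7-(benzyloxy)-2-(4-methoxyphenyl)-4-oxochromane-5-carboxylate | COC(=O)c1cc(OCc2ccccc2)cc2O[C@@H](c3ccc(OC)cc3)CC(=O)c12 | intermediate
8 | methyl (2R)-7-(benzyloxy)-4-methoxy-2-(4-methoxyphenyl)-2H-chromene-5-carboxylate | COC(=O)c1cc(OCc2ccccc2)cc2O[C@@H](c3ccc(OC)cc3)C=C(OC)c12 | intermediate (not isolated)
9 | dimethyl (2R,3R)-6-(benzyloxy)-2-(4-methoxyphenyl)-2,3-dihydro-1-benzofuran-3,4-dicarboxylate | COC(=O)c1cc(OCc2ccccc2)cc2O[C@@H](c3ccc(OC)cc3)[C@H](C(=O)OC)c12 | intermediate
10 | dimethyl (2R,3R)-5-acetyl-6-(benzyloxy)-2-(4-methoxyphenyl)-2,3-dihydro-1-benzofuran-3,4-dicarboxylate | COC(=O)c1c(C(C)=O)c(OCc2ccccc2)cc2O[C@@H](c3ccc(OC)cc3)[C@H](C(=O)OC)c12 | intermediate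
11 | dimethyl (2R,3R)-5-acetyl-6-hydroxy-2-(4-methoxyphenyl)-2,3-dihydro-1-benzofuran-3,4-dicarboxylate | COC(=O)c1c(C(C)=O)c(O)cc2O[C@@H](c3ccc(OC)cc3)[C@H](C(=O)OC)c12 | intermediate
12 | dimethyl (2R,3R)-5-[(E)-3-(dimethylamino)prop-2-enoyl]-6-hydroxy-2-(4-methoxyphenyl)-2,3-dihydro-1-benzofuran-3,4-dicarboxylate | COC(=O)c1c(C(=O)/C=C/N(C)C)c(O)cc2O[C@@H](c3ccc(OC)cc3)[C@H](C(=O)OC)c12 | intermediate (not isolated)
13 | dimethyl (2R,3R)-2-(4-methoxyphenyl)-5-oxo-2,3-dihydro-5H-furo[3,2-g]chromene-3,4-dicarboxylate | COC(=O)c1c2c(=O)ccoc2cc2O[C@@H](c3ccc(OC)cc3)[C@H](C(=O)OC)c12 | intermediate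
14 | dimethyl (2R,3R,7R)-2,7-bis(4-methoxyphenyl)-5-oxo-2,3,6,7-tetrahydro-5H-furo[3,2-g]chromene-3,4-dicarboxylate | COC(=O)c1c2C(=O)C[C@H](c3ccc(OC)cc3)Oc2cc2O[C@@H](c3ccc(OC)cc3)[C@H](C(=O)OC)c12 | intermediate
15 | dimethyl (2R,3R,7R)-5-methoxy-2,7-bis(4-methoxyphenyl)-2,3-dihydro-7H-furo[3,2-g]chromene-3,4-dicarboxylate | COC(=O)c1c2C(OC)=C[C@H](c3ccc(OC)cc3)Oc2cc2O[C@@H](c3ccc(OC)cc3)[C@H](C(=O)OC)c12 | intermediate (not isolated)
16 | trimethyl (2R,3R,5R,6R)-2,6-bis(4-methoxyphenyl)-2,3,5,6-tetrahydrobenzo[1,2-b:5,4-b']difuran-3,4,5-tricarboxylate | COC(=O)c1c2[C@@H](C(=O)OC)[C@H](c3ccc(OC)cc3)Oc2cc2O[C@@H](c3ccc(OC)cc3)[C@H](C(=O)OC)c12 | intermediate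
17 | (2R,3R,5R,6R)-4-(methoxycarbonyl)-2,6-bis(4-methoxyphenyl)-2,3,5,6-tetrahydrobenzo[1,2-b:5,4-b']difuran-3,5-dicarboxylic acid | COC(=O)c1c2[C@@H](C(=O)O)[C@H](c3ccc(OC)cc3)Oc2cc2O[C@@H](c3ccc(OC)cc3)[C@H](C(=O)O)c12 | intermediate
18 | 3,5-bis(1,3-dioxoisoindolin-2-yl) 4-methyl (2R,3R,5R,6R)-2,6-bis(4-methoxyphenyl)-2,3,5,6-tetrahydrobenzo[1,2-b:5,4-b']difuran-3,4,5-tricarboxylate | COC(=O)c1c2[C@@H](C(=O)ON3C(=O)c4ccccc4C3=O)[C@H](c3ccc(OC)cc3)Oc2cc2O[C@@H](c3ccc(OC)cc3)[C@H](C(=O)ON3C(=O)c4ccccc4C3=O)c12 | intermediate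
19 | 1-bromo-3,5-dimethoxybenzene | COc1cc(Br)cc(OC)c1 | starting material
20 | (3,5-dimethoxyphenyl)magnesium bromide | COc1cc([Mg]Br)cc(OC)c1 | intermediate (not isolated)
21 | (3,5-dimethoxyphenyl)zinc chloride | COc1cc([Zn]Cl)cc(OC)c1 | intermediate (not isolated)
22 | methyl (2R,3R,5R,6R)-3,5-bis(3,5-dimethoxyphenyl)-2,6-bis(4-methoxyphenyl)-2,3,5,6-tetrahydrobenzo[1,2-b:5,4-b']difuran-4-carboxylate | COC(=O)c1c2[C@@H](c3cc(OC)cc(OC)c3)[C@H](c3ccc(OC)cc3)Oc2cc2O[C@@H](c3ccc(OC)cc3)[C@H](c3cc(OC)cc(OC)c3)c12 | intermediate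
23 | [(2R,3R,5R,6R)-3,5-bis(3,5-dimethoxyphenyl)-2,6-bis(4-methoxyphenyl)-2,3,5,6-tetrahydrobenzo[1,2-b:5,4-b']difuran-4-yl]methanol | OCc1c2[C@@H](c3cc(OC)cc(OC)c3)[C@H](c3ccc(OC)cc3)Oc2cc2O[C@@H](c3ccc(OC)cc3)[C@H](c3cc(OC)cc(OC)c3)c12 | intermediate
24 | (2R,3R,5R,6R)-3,5-bis(3,5-dimethoxyphenyl)-2,6-bis(4-methoxyphenyl)-2,3,5,6-tetrahydrobenzo[1,2-b:5,4-b']difuran-4-carbaldehyde | O=Cc1c2[C@@H](c3cc(OC)cc(OC)c3)[C@H](c3ccc(OC)cc3)Oc2cc2O[C@@H](c3ccc(OC)cc3)[C@H](c3cc(OC)cc(OC)c3)c12 | intermediate
25 | (2,4-dimethoxyphenyl)methanol | COc1ccc(CO)c(OC)c1 | starting material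
26 | diethyl (2,4-dimethoxybenzyl)phosphonate | CCOP(=O)(Cc1ccc(OC)cc1OC)OCC | intermediate
27 | (2R,3R,5R,6R)-4-[(E)-2-(2,4-dimethoxyphenyl)ethenyl]-3,5-bis(3,5-dimethoxyphenyl)-2,6-bis(4-methoxyphenyl)-2,3,5,6-tetrahydrobenzo[1,2-b:5,4-b']difuran | COc1ccc(/C=C/c2c3[C@@H](c4cc(OC)cc(OC)c4)[C@H](c4ccc(OC)cc4)Oc3cc3O[C@@H](c4ccc(OC)cc4)[C@H](c4cc(OC)cc(OC)c4)c23)c(OC)c1 | intermediate
28 | octa-O-methyl ether of the target (all five stereocentres R) | COc1ccc([C@@H]2Oc3cc4c5c(c3[C@H]2c2cc(OC)cc(OC)c2)C[C@H](c2ccc(OC)cc2OC)c2c(OC)cc(OC)cc2[C@H]5[C@H](c2ccc(OC)cc2)O4)cc1 | intermediate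
29 | target CNP0154047.1 (all five stereocentres R) | Oc1ccc([C@@H]2Oc3cc4c5c(c3[C@H]2c2cc(O)cc(O)c2)C[C@H](c2ccc(O)cc2O)c2c(O)cc(O)cc2[C@H]5[C@H](c2ccc(O)cc2)O4)cc1 | target

**Step count**

Total step count: 19. Longest linear sequence: 18 (steps 1–15 and 17–19; step 16 prepares the phosphonate).

**Three steps most likely to fail**

1. Step 5 (key step). Enol ether formation at C4 may be slowed by the peri ester, which can also trap the C4 oxocarbenium ion as a cyclic pseudo-ester. Dehydrogenation to the flavone, or migration of the 2-aryl group to C3, may then compete with the shift of the fused arene. Long exposure to acid may also erode the C2 configuration through reversible ionisation of the 4-methoxybenzylic C2–O bond. Fallback: a Wolff ring contraction, which makes the same arene–C3 bond by a carbene-type 1,2-shift under neutral conditions. It sets out from 7. Acid-catalysed nitrosation at C3 (isoamyl nitrite, HCl, THF, 0 °C) would give methyl (2S)-7-(benzyloxy)-3-(hydroxyimino)-2-(4-methoxyphenyl)-4-oxochromane-5-carboxylate F1 (same arrangement in space at C2; only the descriptor changes). A Forster reaction (NH2Cl, aq. NaOH, 0 °C) would convert it into methyl (2S)-7-(benzyloxy)-3-diazo-2-(4-methoxyphenyl)-4-oxochromane-5-carboxylate F2. Irradiation in methanol, where the fused arene migrates from C4 to C3 and the ketene takes up methanol, followed by NaOMe equilibration, comes back to the route at 9.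

2. Step 13. The two benzylic radicals may dimerise, be reduced to C–H or fragment before nickel captures them; the second coupling may stall after the first; capture may not be fully anti to the 2-aryl groups. Fallback: metallaphotoredox decarboxylative arylation of the free acids, which forms the radicals slowly from the carboxylates and needs neither redox-active ester nor arylzinc. It sets out from 17 and couples it with 19 (Ir[dF(CF3)ppy]2(dtbbpy)PF6, NiCl2·glyme, 4,4'-di-tert-butyl-2,2'-bipyridine, Cs2CO3, DMF, blue light), and comes back to the route at 22 without a new compound.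

3. Step 6. Acylation may take place at the wrong site (C7 between the two oxygens, or the anisyl ring), and the Lewis acid may cleave the benzyl ether or open the dihydrofuran at its benzylic C2–O bond. Fallback: cross-coupling in place of electrophilic acylation. It sets out from 9. Bromination with N-bromosuccinimide in MeCN at 0 °C (3,5-dialkoxybenzoates brominate ortho to the ester) would give dimethyl (2R,3R)-6-(benzyloxy)-5-bromo-2-(4-methoxyphenyl)-2,3-dihydro-1-benzofuran-3,4-dicarboxylate F3. Stille coupling with tributyl(1-ethoxyvinyl)stannane (Pd(PPh3)4, toluene, 100 °C) would give dimethyl (2R,3R)-6-(benzyloxy)-5-(1-ethoxyethenyl)-2-(4-methoxyphenyl)-2,3-dihydro-1-benzofuran-3,4-dicarboxylate F4. Dilute HCl would hydrolyse the enol ether and come back to the route at 10.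

**Further compounds**

F1 | step 5 | methyl (2S)-7-(benzyloxy)-3-(hydroxyimino)-2-(4-methoxyphenyl)-4-oxochromane-5-carboxylate | COC(=O)c1cc(OCc2ccccc2)cc2O[C@@H](c3ccc(OC)cc3)C(=NO)C(=O)c12
F2 | step 5 | methyl (2S)-7-(benzyloxy)-3-diazo-2-(4-methoxyphenyl)-4-oxochromane-5-carboxylate | COC(=O)c1cc(OCc2ccccc2)cc2O[C@@H](c3ccc(OC)cc3)C(=[N+]=[N-])C(=O)c12
F0 | step 13 | none | none
F3 | step 6 | dimethyl (2R,3R)-6-(benzyloxy)-5-bromo-2-(4-methoxyphenyl)-2,3-dihydro-1-benzofuran-3,4-dicarboxylate | COC(=O)c1c(Br)c(OCc2ccccc2)cc2O[C@@H](c3ccc(OC)cc3)[C@H](C(=O)OC)c12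
F4 | step 6 | dimethyl (2R,3R)-6-(benzyloxy)-5-(1-ethoxyethenyl)-2-(4-methoxyphenyl)-2,3-dihydro-1-benzofuran-3,4-dicarboxylate | CCOC(=C)c1c(OCc2ccccc2)cc2O[C@@H](c3ccc(OC)cc3)[C@H](C(=O)OC)c2c1C(=O)OC
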